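**Retrosynthetic overview**

1. Numbering: C1 acid, C2 (Me), C3–C6 dioxane carbons, C7–C8 linker, ring B C9=C10(Me)–C11–C12–C17–C18(Me2), ring A C12–C13=C14(Me)–C15–C16–C17. The strategy rests on ring A plus C18 being a p-menth-1-ene, so (S)-limonene supplies C12–C18 and the C17 configuration, and on the crowded C9–C18 bond that links quaternary C18 to the tetrasubstituted C9=C10 alkene of ring B.
2. 1,2-Dioxane (formed last): C3–O by 6-exo SN2 closure of a C6 tertiary hydroperoxide on a C3 mesylate; C2/C3 from an Evans syn-aldol; C6–OOH from a Sharpless epoxide opened by H2O2 with inversion.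
3. Ring B (formed second, key step): C9–C18 by ipso attack of a Z-vinylsilane on the C18 terpinyl-type cation generated from the tertiary carbinol.
4. Z-vinylsilane arm: syn-methylmagnesiation of a silylalkyne, iodinolysis and Negishi coupling; C12 is set cis to C17 by an Eschenmoser–Claisen shift from the syn dienol.
5. Ring order: A (chiral pool) → B (step 10) → dioxane (step 22).

Key step: step 10

Shorthand in names: "menthenyl" = (1R,6S)-3-methyl-6-(prop-1-en-2-yl)cyclohex-2-en-1-yl (ring substituents cis); "octalinyl" = (4aR,8aS)-1,1,3,6-tetramethyl-1,4,4a,7,8,8a-hexahydronaphthalen-2-yl (cis-fused).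

Assumption: the α-silylvinylmagnesium 12 is taken to hold its geometry until low-temperature iodinolysis, and both C–O substitutions (C6 in step 14, C3 in step 22) are taken to go with inversion.

**Route**

Step 1
Reactants: 1 (S)-limonene
Product: 3 (1R,2S,4S)-limonene 1,2-oxide (epoxide O syn to isopropenyl), via bromohydrin 2 (not isolated)
Conditions: NBS, acetone/H2O, 0 °C; then aq NaOH, rt
Reagents that add atoms: water, O
Why: Halohydrin epoxidation: the bromonium ion forms on the more electron-rich ring alkene, water opens it trans-diaxially at tertiary C1 (Fürst–Plattner) and hydroxide closes the bromohydrin, which should place the epoxide oxygen on the isopropenyl face.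

Step 2
Reactants: 3 (1R,2S,4S)-limonene 1,2-oxide
Product: 6 (1R,4S)-1-methyl-4-(prop-1-en-2-yl)cyclohex-2-en-1-ol (OH syn to isopropenyl), via hydroxy selenide 4 (not isolated), via selenoxide 5 (not isolated)
Conditions: PhSeSePh, NaBH4, EtOH, rt to reflux; then THF, 30% H2O2, 0 °C to rt
Reagents that add atoms: none
Why: Sharpless–Lauer epoxide-to-allylic-alcohol transposition: phenylselenide opens this oxide trans-diaxially at secondary C2 so the C1–O bond is kept, and selenoxide syn-elimination can only go toward C3.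

Step 3
Reactants: 6 the syn dienol; 7 N,N-dimethylacetamide dimethyl acetal
Product: 8 N,N-dimethyl-2-(menthenyl)acetamide
Conditions: xylenes, 140 °C, MeOH distilled off
Reagents that add atoms: N,N-dimethylacetamide dimethyl acetal (7), CN(C)C(C)(OC)OC
Why: Eschenmoser–Claisen rearrangement: the ketene N,O-acetal of the tertiary allylic alcohol shifts suprafacially, so the C–O bond is exchanged for the C12–C11 bond on the same face (cis to isopropenyl at C17) and the alkene moves to C13=C14.

Step 4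
Reactants: 8 N,N-dimethyl-2-(menthenyl)acetamide
Product: 9 2-(menthenyl)acetaldehyde
Conditions: Cp2Zr(H)Cl (1.5 equiv), THF, rt, short time
Reagents that add atoms: none
Why: Schwartz-reagent reduction of a tertiary amide stops at the aldehyde through a zirconated hemiaminal and should be faster than hydrozirconation of the 1,1-di- and trisubstituted alkenes.

Step 5
Reactants: 9 2-(menthenyl)acetaldehyde
Product: 10 3-(menthenyl)prop-1-yne
Conditions: dimethyl (1-diazo-2-oxopropyl)phosphonate, K2CO3, MeOH, 0 °C to rt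
Reagents that add atoms: Ohira–Bestmann reagent, CC(=O)C(=[N+]=[N-])P(=O)(OC)OC
Why: Seyferth–Gilbert homologation in the Ohira–Bestmann form converts the CH2–CHO unit (no epimerisable centre next to it) into the terminal alkyne under mild base.

Step 6
Reactants: 10 3-(menthenyl)prop-1-yne
Product: 11 trimethyl[3-(menthenyl)prop-1-yn-1-yl]silane
Conditions: n-BuLi, THF, −78 °C; TMSCl, −78 °C to rt
Reagents that add atoms: chlorotrimethylsilane, C[Si](C)(C)Cl
Why: Acetylide formation and C-silylation, a standard alkyne protection that also installs the silicon needed at C9.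

Step 7
Reactants: 11 the silylalkyne
Product: 13 [(E)-1-iodo-2-methyl-3-(menthenyl)prop-1-en-1-yl]trimethylsilane (Si cis to C11), via vinylmagnesium bromide 12 (not isolated)
Conditions: MeMgBr, Ni(acac)2 (10 mol %), Me3Al (10 mol %), THF, 0 °C to rt; then I2, THF, −78 °C
Reagents that add atoms: methylmagnesium bromide, C[Mg]Br; iodine, II
Why: Nickel-catalysed carbomagnesiation of a 1-silylalkyne should add methyl to C10 and magnesium to the silicon-bearing C9 in a syn sense, and prompt iodinolysis with retention fixes silicon cis to C11 (geometric purity is checked at this crystallisable or chromatographable iodide).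

Step 8
Reactants: 13 the α-silyl vinyl iodide; 14 2-(2-bromoethyl)-2-methyl-1,3-dioxolane
Product: 17 (Z)-6-methyl-7-(menthenyl)-5-(trimethylsilyl)hept-5-en-2-one, via zinc reagent 15 (not isolated), via ketal 16 (not isolated)
Conditions: 14, Zn dust, LiCl, THF, 50 °C; 13, Pd(OAc)2/SPhos (cat.), THF, rt to 50 °C; then 1 M HCl, THF, rt
Reagents that add atoms: 2-(2-bromoethyl)-2-methyl-1,3-dioxolane (14, as its zinc reagent), CC1(CCBr)OCCO1; water, O
Why: Negishi sp2–sp3 coupling proceeds with retention of alkene geometry at the hindered vinyl iodide, and the dioxolane is hydrolysed in the acidic work-up under conditions too mild for protodesilylation.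

Step 9
Reactants: 17 the isopropenyl vinylsilane ketone
Product: 18 (Z)-7-[(1R,6S)-6-(2-hydroxypropan-2-yl)-3-methylcyclohex-2-en-1-yl]-6-methyl-5-(trimethylsilyl)hept-5-en-2-one
Conditions: Co(acac)2 (cat.), PhSiH3, O2 (1 atm), THF, rt
Reagents that add atoms: dioxygen, O=O
Why: Mukaiyama hydration (hydrogen-atom transfer, O2 trapping) is Markovnikov-selective and should pick the 1,1-disubstituted isopropenyl group over the trisubstituted ring alkene and the tetrasubstituted vinylsilane.

Step 10
Reactants: 18 the C18 tertiary carbinol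
Product: 19 4-(octalinyl)butan-2-one
Conditions: TiCl4 (2.2 equiv), 2,6-di-tert-butyl-4-methylpyridine (1.1 equiv), CH2Cl2, −78 to −40 °C
Reagents that add atoms: none
Why: TiCl4 ionises the C18 carbinol (through its titanate or tertiary chloride) to an α-terpinyl-type cation, which is attacked by the silicon-bearing C9 of the cis side arm; the charge then sits at C10, tertiary and β to silicon, and loss of the silyl group restores C9=C10 exactly where the silicon was. The closest known reaction type is the vinylsilane-terminated cation–olefin cyclisation in the endocyclic mode, here with the less common tertiary-carbocation initiator. Ring B closes 6-endo with respect to the vinylsilane (C9 and C10 both become ring atoms), which only the Z isomer with silicon cis to C11 can do. No new stereocentre is formed; the cis ring fusion is carried over from the cis C12/C17 pattern set in steps 1–3. The step needs C9 to trap the cation faster than proton loss, a C17-to-C18 hydride shift, attack by the C13=C14 alkene or protodesilylation; the cis arm holds C9 within six-ring reach, the β-silicon effect directs bonding to C9 and fixes the alkene position, and the hindered base removes HCl.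

Step 11
Reactants: 19 4-(octalinyl)butan-2-one
Product: 21 4-(octalinyl)but-1-yne, via enol phosphate 20 (not isolated)
Conditions: LDA, THF, −78 °C; ClP(O)(OEt)2; then LDA (2.3 equiv), −78 °C to rt
Reagents that add atoms: none
Why: Negishi's methyl ketone-to-alkyne protocol: kinetic deprotonation on the methyl side gives the terminal enol phosphate, which undergoes β-elimination with LDA.

Step 12
Reactants: 21 4-(octalinyl)but-1-yne
Product: 23 (E)-3-methyl-5-(octalinyl)pent-2-en-1-ol, via alkenylalane 22 (not isolated)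
Conditions: Me3Al, Cp2ZrCl2 (cat.), CH2Cl2, rt; then n-BuLi, THF, −78 °C; (CH2O)n, rt
Reagents that add atoms: trimethylaluminium, C[Al](C)C; paraformaldehyde (as formaldehyde), C=O
Why: Zirconium-catalysed carboalumination (Negishi) adds Me–Al syn across the terminal alkyne and the derived alanate is hydroxymethylated with retention, which should give the E-trisubstituted allylic alcohol without the E/Z mixture of a ketone olefination.

Step 13
Reactants: 23 the E-allylic alcohol
Product: 24 [(2S,3S)-3-methyl-3-[2-(octalinyl)ethyl]oxiran-2-yl]methanol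
Conditions: Ti(OiPr)4 (cat.), L-(+)-diethyl tartrate, t-BuOOH, 4 Å MS, CH2Cl2, −20 °C
Reagents that add atoms: tert-butyl hydroperoxide, CC(C)(C)OO
Why: Sharpless asymmetric epoxidation under reagent control (L-(+)-tartrate, same sense as for geraniol) sets C6 and the transient C5, and the hydroxyl-directed titanium peroxide leaves the isolated ring alkenes alone.

Step 14
Reactants: 24 the (2S,3S)-epoxy alcohol
Product: 25 (2S,3R)-3-hydroperoxy-3-methyl-5-(octalinyl)pentane-1,2-diol
Conditions: anhydrous H2O2 in Et2O (excess), phosphomolybdic acid (cat.), 0 °C to rt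
Reagents that add atoms: hydrogen peroxide, OO
Why: Molybdenum-catalysed perhydrolysis opens the epoxide at the tertiary carbon with inversion (borderline SN2), which should give the (R)-configured C6–OOH of the target.

Step 15
Reactants: 25 the hydroperoxy diol
Product: 27 (R)-2-[(2-methoxypropan-2-yl)peroxy]-2-methyl-4-(octalinyl)butanal, via hydroperoxy aldehyde 26 (not isolated)
Conditions: NaIO4, THF/pH 7 buffer, 0 °C; then 2-methoxypropene, PPTS (cat.), CH2Cl2, 0 °C
Reagents that add atoms: 2-methoxypropene, COC(C)=C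
Why: Periodate glycol cleavage (inert to the hydroperoxide) excises C4 and turns C5 into the aldehyde, and the hydroperoxide is masked at once as the peroxyketal; C6 carries no hydrogen and cannot epimerise.

Step 16
Reactants: 27 the α-peroxy aldehyde; 28 triethyl phosphonoacetate
Product: 29 ethyl (R,E)-4-[(2-methoxypropan-2-yl)peroxy]-4-methyl-6-(octalinyl)hex-2-enoate
Conditions: 28, NaH, THF, 0 °C; then 27, 0 °C to rt
Reagents that add atoms: triethyl phosphonoacetate (28), CCOC(=O)CP(=O)(OCC)OCC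
Why: Horner–Wadsworth–Emmons olefination of a non-enolisable aldehyde adds C4 and C3, and the peroxyketal is stable to the basic phosphonate anion.

Step 17
Reactants: 29 the enoate
Product: 30 ethyl (R)-4-[(2-methoxypropan-2-yl)peroxy]-4-methyl-6-(octalinyl)hexanoate
Conditions: 2-nitrobenzenesulfonylhydrazide (excess), Et3N, CH2Cl2, rt
Reagents that add atoms: none
Why: Diimide reduction transfers H2 concertedly to the disubstituted C4=C5 bond and should spare the O–O bond and the tri- and tetrasubstituted ring alkenes.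

Step 18
Reactants: 30 the saturated ester
Product: 31 (R)-4-[(2-methoxypropan-2-yl)peroxy]-4-methyl-6-(octalinyl)hexanal
Conditions: DIBAL (1.1 equiv), CH2Cl2, −78 °C
Reagents that add atoms: none
Why: Partial ester reduction with DIBAL at −78 °C stops at the aldehyde through the stable aluminium hemiacetal, at a temperature where the dialkyl peroxyketal should survive.

Step 19
Reactants: 31 the C3 aldehyde; 32 (R)-4-benzyl-3-propionyloxazolidin-2-one
Product: 33 (R)-4-benzyl-3-[(2R,3S,6R)-3-hydroxy-6-[(2-methoxypropan-2-yl)peroxy]-2,6-dimethyl-8-(octalinyl)octanoyl]oxazolidin-2-one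
Conditions: 32, Bu2BOTf, i-Pr2NEt, CH2Cl2, −78 to 0 °C; then 31, −78 to 0 °C; pH 7 buffer, MeOH, H2O2
Reagents that add atoms: (R)-4-benzyl-3-propionyloxazolidin-2-one (32), CCC(=O)N1[C@H](Cc2ccccc2)COC1=O
Why: Evans syn-aldol through the Z-boron enolate and a Zimmerman–Traxler transition state: the (R)-auxiliary sets C2 as in the target and C3 with the configuration opposite to the target, ready for inversion in step 22.

Step 20
Reactants: 33 the aldol adduct
Product: 34 (2S,3S,6R)-6-[(2-methoxypropan-2-yl)peroxy]-2,6-dimethyl-8-(octalinyl)octane-1,3-diol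
Conditions: NaBH4, THF/H2O, 0 °C to rt
Reagents that add atoms: none
Why: Borohydride reductive cleavage of the N-acyl oxazolidinone gives the primary alcohol and takes C1 out of the carbonyl oxidation level so that the later C3 mesylate cannot eliminate by E1cB; borohydride does not reduce dialkyl peroxides.

Step 21
Reactants: 34 the 1,3-diol
Product: 36 (2S,3S,6R)-1-[(tert-butyldimethylsilyl)oxy]-6-[(2-methoxypropan-2-yl)peroxy]-2,6-dimethyl-8-(octalinyl)octan-3-yl methanesulfonate, via silyl ether 35 (not isolated)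
Conditions: TBSCl, imidazole, CH2Cl2, 0 °C; then MsCl, Et3N, 0 °C
Reagents that add atoms: tert-butyldimethylsilyl chloride, CC(C)(C)[Si](C)(C)Cl; methanesulfonyl chloride, CS(=O)(=O)Cl
Why: Selective silylation of the primary hydroxyl followed by sulfonylation of the remaining C3 hydroxyl (both with retention) turns C3 into the electrophile.

Step 22
Reactants: 36 the mesylate
Product: 38 (2S)-2-[(3R,6R)-6-methyl-6-[2-(octalinyl)ethyl]-1,2-dioxan-3-yl]propan-1-ol, via hydroperoxy mesylate 37 (not isolated)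
Conditions: CSA (cat.), MeOH, 0 °C; then KOt-Bu (1.0 equiv), 18-crown-6, THF, 0 °C
Reagents that add atoms: none
Why: Acidic methanolysis removes the peroxyketal and the silyl ether, and the more acidic hydroperoxide is then deprotonated selectively and displaces the C3 mesylate by intramolecular 6-exo-tet SN2 (hydroperoxide alkylation) with inversion, which sets C3 as R.

Step 23
Reactants: 38 the dioxane alcohol
Product: 39 (2R)-2-[(3R,6R)-6-methyl-6-[2-(octalinyl)ethyl]-1,2-dioxan-3-yl]propanoic acid (CNP0122760.1)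
Conditions: TEMPO (cat.), PhI(OAc)2, MeCN/H2O, rt
Reagents that add atoms: water, O
Why: TEMPO/PhI(OAc)2 oxidation in wet acetonitrile takes the primary alcohol through the aldehyde hydrate to the acid under near-neutral conditions that should leave the peroxide, the ring alkenes and the C2 centre untouched.

**Compound list**

1 | (S)-limonene | CC1=CC[C@@H](C(C)=C)CC1 | starting material
2 | (1R,2R,4S)-2-bromo-1-methyl-4-(prop-1-en-2-yl)cyclohexan-1-ol | C[C@]1(O)[C@H](Br)C[C@@H](C(C)=C)CC1 | intermediate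
3 | (1R,2S,4S)-limonene 1,2-oxide | C[C@]12O[C@H]1C[C@@H](C(C)=C)CC2 | intermediate
4 | (1R,2R,4S)-1-methyl-2-(phenylselanyl)-4-(prop-1-en-2-yl)cyclohexan-1-ol | C[C@]1(O)[C@H]([Se]c2ccccc2)C[C@@H](C(C)=C)CC1 | intermediate
5 | selenoxide of 4 | C[C@]1(O)[C@H]([Se](=O)c2ccccc2)C[C@@H](C(C)=C)CC1 | intermediate
6 | (1R,4S)-1-methyl-4-(prop-1-en-2-yl)cyclohex-2-en-1-ol | C[C@]1(O)C=C[C@@H](C(C)=C)CC1 | intermediate
7 | N,N-dimethylacetamide dimethyl acetal | CN(C)C(C)(OC)OC | starting material
8 | N,N-dimethyl-2-(menthenyl)acetamide | CC1=C[C@@H](CC(=O)N(C)C)[C@@H](C(C)=C)CC1 | intermediate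
9 | 2-(menthenyl)acetaldehyde | CC1=C[C@@H](CC=O)[C@@H](C(C)=C)CC1 | intermediate
10 | 3-(menthenyl)prop-1-yne | CC1=C[C@@H](CC#C)[C@@H](C(C)=C)CC1 | intermediate
11 | trimethyl[3-(menthenyl)prop-1-yn-1-yl]silane | CC1=C[C@@H](CC#C[Si](C)(C)C)[C@@H](C(C)=C)CC1 | intermediate
12 | [(Z)-2-methyl-3-(menthenyl)-1-(trimethylsilyl)prop-1-en-1-yl]magnesium bromide | CC1=C[C@@H](C/C(C)=C(/[Mg]Br)[Si](C)(C)C)[C@@H](C(C)=C)CC1 | intermediate
13 | [(E)-1-iodo-2-methyl-3-(menthenyl)prop-1-en-1-yl]trimethylsilane | CC1=C[C@@H](C/C(C)=C(/I)[Si](C)(C)C)[C@@H](C(C)=C)CC1 | intermediate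
14 | 2-(2-bromoethyl)-2-methyl-1,3-dioxolane | CC1(CCBr)OCCO1 | starting material
15 | [2-(2-methyl-1,3-dioxolan-2-yl)ethyl]zinc bromide | CC1(CC[Zn]Br)OCCO1 | intermediate
16 | 2-methyl-2-[(Z)-4-methyl-5-(menthenyl)-3-(trimethylsilyl)pent-3-en-1-yl]-1,3-dioxolane | CC1=C[C@@H](C/C(C)=C(/CCC2(C)OCCO2)[Si](C)(C)C)[C@@H](C(C)=C)CC1 | intermediate
17 | (Z)-6-methyl-7-(menthenyl)-5-(trimethylsilyl)hept-5-en-2-one | CC1=C[C@@H](C/C(C)=C(/CCC(C)=O)[Si](C)(C)C)[C@@H](C(C)=C)CC1 | intermediate
18 | (Z)-7-[(1R,6S)-6-(2-hydroxypropan-2-yl)-3-methylcyclohex-2-en-1-yl]-6-methyl-5-(trimethylsilyl)hept-5-en-2-one | CC1=C[C@@H](C/C(C)=C(/CCC(C)=O)[Si](C)(C)C)[C@@H](C(C)(C)O)CC1 | intermediate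
19 | 4-(octalinyl)butan-2-one | CC1=C[C@H]2CC(C)=C(CCC(C)=O)C(C)(C)[C@H]2CC1 | intermediate
20 | diethyl 5-(octalinyl)pent-1-en-2-yl phosphate | CC1=C[C@H]2CC(C)=C(CCC(=C)OP(=O)(OCC)OCC)C(C)(C)[C@H]2CC1 | intermediate
21 | 4-(octalinyl)but-1-yne | CC1=C[C@H]2CC(C)=C(CCC#C)C(C)(C)[C@H]2CC1 | intermediate
22 | dimethyl[(E)-2-methyl-4-(octalinyl)but-1-en-1-yl]alane | CC1=C[C@H]2CC(C)=C(CC/C(C)=C/[Al](C)C)C(C)(C)[C@H]2CC1 | intermediate
23 | (E)-3-methyl-5-(octalinyl)pent-2-en-1-ol | CC1=C[C@H]2CC(C)=C(CC/C(C)=C/CO)C(C)(C)[C@H]2CC1 | intermediate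
24 | [(2S,3S)-3-methyl-3-[2-(octalinyl)ethyl]oxiran-2-yl]methanol | CC1=C[C@H]2CC(C)=C(CC[C@]3(C)O[C@H]3CO)C(C)(C)[C@H]2CC1 | intermediate
25 | (2S,3R)-3-hydroperoxy-3-methyl-5-(octalinyl)pentane-1,2-diol | CC1=C[C@H]2CC(C)=C(CC[C@@](C)(OO)[C@@H](O)CO)C(C)(C)[C@H]2CC1 | intermediate
26 | (R)-2-hydroperoxy-2-methyl-4-(octalinyl)butanal | CC1=C[C@H]2CC(C)=C(CC[C@@](C)(OO)C=O)C(C)(C)[C@H]2CC1 | intermediate
27 | (R)-2-[(2-methoxypropan-2-yl)peroxy]-2-methyl-4-(octalinyl)butanal | CC1=C[C@H]2CC(C)=C(CC[C@@](C)(OOC(C)(C)OC)C=O)C(C)(C)[C@H]2CC1 | intermediate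
28 | triethyl phosphonoacetate | CCOC(=O)CP(=O)(OCC)OCC | starting material
29 | ethyl (R,E)-4-[(2-methoxypropan-2-yl)peroxy]-4-methyl-6-(octalinyl)hex-2-enoate | CC1=C[C@H]2CC(C)=C(CC[C@@](C)(OOC(C)(C)OC)/C=C/C(=O)OCC)C(C)(C)[C@H]2CC1 | intermediate
30 | ethyl (R)-4-[(2-methoxypropan-2-yl)peroxy]-4-methyl-6-(octalinyl)hexanoate | CC1=C[C@H]2CC(C)=C(CC[C@@](C)(OOC(C)(C)OC)CCC(=O)OCC)C(C)(C)[C@H]2CC1 | intermediate
31 | (R)-4-[(2-methoxypropan-2-yl)peroxy]-4-methyl-6-(octalinyl)hexanal | CC1=C[C@H]2CC(C)=C(CC[C@@](C)(OOC(C)(C)OC)CCC=O)C(C)(C)[C@H]2CC1 | intermediate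
32 | (R)-4-benzyl-3-propionyloxazolidin-2-one | CCC(=O)N1[C@H](Cc2ccccc2)COC1=O | starting material
33 | (R)-4-benzyl-3-[(2R,3S,6R)-3-hydroxy-6-[(2-methoxypropan-2-yl)peroxy]-2,6-dimethyl-8-(octalinyl)octanoyl]oxazolidin-2-one | CC1=C[C@H]2CC(C)=C(CC[C@@](C)(OOC(C)(C)OC)CC[C@H](O)[C@@H](C)C(=O)N3[C@H](Cc4ccccc4)COC3=O)C(C)(C)[C@H]2CC1 | intermediate
34 | (2S,3S,6R)-6-[(2-methoxypropan-2-yl)peroxy]-2,6-dimethyl-8-(octalinyl)octane-1,3-diol | CC1=C[C@H]2CC(C)=C(CC[C@@](C)(OOC(C)(C)OC)CC[C@H](O)[C@@H](C)CO)C(C)(C)[C@H]2CC1 | intermediate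
35 | (2S,3S,6R)-1-[(tert-butyldimethylsilyl)oxy]-6-[(2-methoxypropan-2-yl)peroxy]-2,6-dimethyl-8-(octalinyl)octan-3-ol | CC1=C[C@H]2CC(C)=C(CC[C@@](C)(OOC(C)(C)OC)CC[C@H](O)[C@@H](C)CO[Si](C)(C)C(C)(C)C)C(C)(C)[C@H]2CC1 | intermediate
36 | (2S,3S,6R)-1-[(tert-butyldimethylsilyl)oxy]-6-[(2-methoxypropan-2-yl)peroxy]-2,6-dimethyl-8-(octalinyl)octan-3-yl methanesulfonate | CC1=C[C@H]2CC(C)=C(CC[C@@](C)(OOC(C)(C)OC)CC[C@H](OS(C)(=O)=O)[C@@H](C)CO[Si](C)(C)C(C)(C)C)C(C)(C)[C@H]2CC1 | intermediate
37 | (2S,3S,6R)-6-hydroperoxy-1-hydroxy-2,6-dimethyl-8-(octalinyl)octan-3-yl methanesulfonate | CC1=C[C@H]2CC(C)=C(CC[C@@](C)(OO)CC[C@H](OS(C)(=O)=O)[C@@H](C)CO)C(C)(C)[C@H]2CC1 | intermediate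
38 | (2S)-2-[(3R,6R)-6-methyl-6-[2-(octalinyl)ethyl]-1,2-dioxan-3-yl]propan-1-ol | CC1=C[C@H]2CC(C)=C(CC[C@]3(C)CC[C@H]([C@@H](C)CO)OO3)C(C)(C)[C@H]2CC1 | intermediate
39 | (2R)-2-[(3R,6R)-6-methyl-6-[2-(octalinyl)ethyl]-1,2-dioxan-3-yl]propanoic acid (CNP0122760.1) | CC1=C[C@H]2CC(C)=C(CC[C@]3(C)CC[C@H]([C@@H](C)C(=O)O)OO3)C(C)(C)[C@H]2CC1 | target

**Totals and risks**

Total step count: 23. Longest linear sequence: 23 steps from (S)-limonene (compounds 7, 14, 28 and 32 are bought and enter directly).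

Steps most likely to fail:

Step 10 (key cyclisation). The tertiary cation may lose a proton or accept a hydride from C17 before the fully substituted, silicon-bearing C9 can bond, or the vinylsilane may be protodesilylated first. The fallback sets out from alkyne 10 and comes back at ketone 19; it is a silicon-free, proton-terminated closure through a less hindered C9–H alkene. Zirconium-catalysed carboalumination of 10 with Me3Al and iodinolysis should give the (E)-vinyl iodide F1. Negishi coupling of this with zinc reagent 15 should give the ketal F2, and dilute acid releases the (E)-trisubstituted alkenyl ketone F3. Mukaiyama hydration then gives the carbinol F4. Ionisation of F4 under the step 10 conditions, followed by acid equilibration (TsOH) of the double bond into the tetrasubstituted position, should give 19.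

Step 15 (glycol cleavage beside a free hydroperoxide). The unprotected α-hydroperoxy aldehyde may fragment by C–C cleavage before the peroxyketal is in place. The fallback sets out from epoxy alcohol 24 and comes back at aldehyde 27; the hydroperoxide is masked before the diol is cleaved. Pivaloylation of 24 gives the epoxy pivalate F5. Perhydrolysis as in step 14 gives the hydroperoxy alcohol F6. 2-Methoxypropene/PPTS at low temperature gives the peroxyketal F7. K2CO3/MeOH removes the ester to give the diol F8, and periodate cleavage of F8 gives 27.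

Step 22 (peroxide ring closure). E2 loss of the mesylate at the β-branched C3, or base-induced Kornblum–DeLaMare cleavage of the new secondary peroxide, may outrun the 6-exo substitution. The fallback sets out from aldehyde 31 and comes back at the target 39; the ring is closed instead by intramolecular peroxide conjugate addition. Horner–Wadsworth–Emmons reaction of 31 with triethyl 2-phosphonopropionate gives the (E)-2-methyl enoate F9. PPTS/MeOH frees the hydroperoxide F10. Et2NH in CF3CH2OH closes the dioxane by 6-exo oxa-Michael addition. This closure is not stereocontrolled at C2/C3, so the (2R,3R,6R) ethyl ester F11 would have to be separated by chromatography. LiOH hydrolysis of F11 gives 39.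

**Further compounds**

F1 | step 10 | (E)-1-iodo-2-methyl-3-(menthenyl)prop-1-ene | CC1=C[C@@H](C/C(C)=C/I)[C@@H](C(C)=C)CC1
F2 | step 10 | 2-methyl-2-[(E)-4-methyl-5-(menthenyl)pent-3-en-1-yl]-1,3-dioxolane | CC1=C[C@@H](C/C(C)=C/CCC2(C)OCCO2)[C@@H](C(C)=C)CC1
F3 | step 10 | (E)-6-methyl-7-(menthenyl)hept-5-en-2-one | CC1=C[C@@H](C/C(C)=C/CCC(C)=O)[C@@H](C(C)=C)CC1
F4 | step 10 | (E)-7-[(1R,6S)-6-(2-hydroxypropan-2-yl)-3-methylcyclohex-2-en-1-yl]-6-methylhept-5-en-2-one | CC1=C[C@@H](C/C(C)=C/CCC(C)=O)[C@@H](C(C)(C)O)CC1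
F5 | step 15 | pivalate of epoxy alcohol 24 | CC1=C[C@H]2CC(C)=C(CC[C@]3(C)O[C@H]3COC(=O)C(C)(C)C)C(C)(C)[C@H]2CC1
F6 | step 15 | (2S,3R)-3-hydroperoxy-2-hydroxy-3-methyl-5-(octalinyl)pentyl pivalate | CC1=C[C@H]2CC(C)=C(CC[C@@](C)(OO)[C@@H](O)COC(=O)C(C)(C)C)C(C)(C)[C@H]2CC1
F7 | step 15 | (2S,3R)-2-hydroxy-3-[(2-methoxypropan-2-yl)peroxy]-3-methyl-5-(octalinyl)pentyl pivalate | CC1=C[C@H]2CC(C)=C(CC[C@@](C)(OOC(C)(C)OC)[C@@H](O)COC(=O)C(C)(C)C)C(C)(C)[C@H]2CC1
F8 | step 15 | (2S,3R)-3-[(2-methoxypropan-2-yl)peroxy]-3-methyl-5-(octalinyl)pentane-1,2-diol | CC1=C[C@H]2CC(C)=C(CC[C@@](C)(OOC(C)(C)OC)[C@@H](O)CO)C(C)(C)[C@H]2CC1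
F9 | step 22 | ethyl (S,E)-6-[(2-methoxypropan-2-yl)peroxy]-2,6-dimethyl-8-(octalinyl)oct-2-enoate | CC1=C[C@H]2CC(C)=C(CC[C@@](C)(OOC(C)(C)OC)CC/C=C(\C)C(=O)OCC)C(C)(C)[C@H]2CC1
F10 | step 22 | ethyl (S,E)-6-hydroperoxy-2,6-dimethyl-8-(octalinyl)oct-2-enoate | CC1=C[C@H]2CC(C)=C(CC[C@@](C)(OO)CC/C=C(\C)C(=O)OCC)C(C)(C)[C@H]2CC1
F11 | step 22 | ethyl (2R)-2-[(3R,6R)-6-methyl-6-[2-(octalinyl)ethyl]-1,2-dioxan-3-yl]propanoate | CC1=C[C@H]2CC(C)=C(CC[C@]3(C)CC[C@H]([C@@H](C)C(=O)OCC)OO3)C(C)(C)[C@H]2CC1
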